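**Strategy**

- Retrosynthesis: the two tiglate ester C–O bonds (at C7 and C4) are cut first, then the acetate C–O bond. Next come the C6–O and C5–H bonds (syn hydration of a C5=C6 olefin), the C4–H bond (ketone reduction), the two C1–OMe bonds (phenol dearomatization) and last the ring–isopropyl C–C bond.
- Forward: the only ring, the six-membered carbocycle, is the benzene ring of a bromohydroxybenzoate and is never constructed. A Suzuki coupling joins the isopropyl carbons, the 7-silyloxy thymol-type phenol is oxidized to a p-quinone monoketal, the dienone is reduced, one ring olefin is hydrated, the ketone is unmasked and the acyl groups are attached.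
- Enabling feature: C1 (ketone) and C4 (carbinol) sit para on the carbocycle, so the ring is a masked hydroquinone. The C5–H and C6–O bonds are cis to each other and trans to the C4–O bond, which is what a syn H/OH addition to a C5=C6 double bond leaves when it arrives opposite a C4 oxygen substituent.
- Stereochemistry: C4 comes from CBS reduction of the prochiral dienone (reagent control). C5 and C6 come together from one hydroboration–oxidation relayed from C4 (substrate control). Both (E)-olefins come from tiglic acid.

Key step: step 8

Remark: ring atoms carry the target numbering throughout (C1 ketone or its ketal, C2 bearing the C7 oxymethylene, C3 olefinic CH, C4 carbinol, C5 isopropyl-bearing, C6 acetoxy-bearing). The SMILES is read as (4S,5S,6R), with the C4 oxygen and the isopropyl group on one face and the C6 oxygen on the other.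

**Route**

Step 1
Reactants: 1 methyl 4-bromo-3-hydroxybenzoate; 2 isopropenylboronic acid pinacol ester
Product: 3 methyl 3-hydroxy-4-(prop-1-en-2-yl)benzoate
Conditions: Pd(dppf)Cl2 (5 mol %), K2CO3 (3 equiv), 1,4-dioxane/H2O, 80 °C
Reagents that add atoms: none
Why: Suzuki–Miyaura coupling of an electron-poor aryl bromide with an alkenyl pinacol boronate is routine, tolerates the free phenol (as phenoxide) and the ester, and places the three-carbon branch ortho to the hydroxyl and para to the ester.

Step 2
Reactants: 3 methyl 3-hydroxy-4-(prop-1-en-2-yl)benzoate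
Product: 4 methyl 3-hydroxy-4-isopropylbenzoate
Conditions: H2 (1 atm), Pd/C (10 wt %), EtOAc, rt
Reagents that add atoms: none
Why: Heterogeneous catalytic hydrogenation saturates the 1,1-disubstituted styrenic olefin much faster than it touches the arene or the ester, and doing it at the ester stage avoids any benzylic C–O hydrogenolysis later.

Step 3
Reactants: 4 methyl 3-hydroxy-4-isopropylbenzoate
Product: 5 5-(hydroxymethyl)-2-isopropylphenol
Conditions: LiAlH4, THF, 0 °C to rt; then H2O
Reagents that add atoms: none
Why: LiAlH4 reduction of an aryl ester to the benzylic primary alcohol is standard; the phenol only consumes one hydride as an inert phenoxide and is recovered on aqueous work-up.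

Step 4
Reactants: 5 5-(hydroxymethyl)-2-isopropylphenol
Product: 6 5-[(tert-butyldimethylsilyloxy)methyl]-2-isopropylphenol
Conditions: TBSCl (1.05 equiv), imidazole, DMF, 0 °C
Reagents that add atoms: tert-butyldimethylsilyl chloride, CC(C)(C)[Si](C)(C)Cl
Why: Chemoselective imidazole-mediated silylation takes the unhindered primary benzylic hydroxyl in preference to the phenol, as is usual for hydroxybenzyl alcohols, and here the phenol is further shielded by its ortho isopropyl group.

Step 5
Reactants: 6 5-[(tert-butyldimethylsilyloxy)methyl]-2-isopropylphenol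
Product: 8 5-[(tert-butyldimethylsilyloxy)methyl]-2-isopropyl-4,4-dimethoxycyclohexa-2,5-dien-1-one (p-quinone monoketal), via p-methoxyphenol 7 (not isolated)
Conditions: PhI(OAc)2 (2.2 equiv), NaHCO3, MeOH, 0 °C
Reagents that add atoms: methanol, CO
Why: Oxidative dearomatization by the trivalent iodine reagent is known for para-unsubstituted phenols: the first equivalent brings methanol to the free para carbon and the dienone tautomerizes to phenol 7, the second converts 7 into the 4,4-dimethoxy dienone, so the phenol carbon becomes the future C4 carbonyl and the para carbon the future C1 ketal, while the bicarbonate buffer protects the silyl ether and the ketal.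

Step 6
Reactants: 8 p-quinone monoketal
Product: 9 (1S)-5-[(tert-butyldimethylsilyloxy)methyl]-2-isopropyl-4,4-dimethoxycyclohexa-2,5-dien-1-ol ((4S)-quinol ketal in target numbering)
Conditions: (R)-2-methyl-CBS-oxazaborolidine (0.5 equiv), catecholborane (1.5 equiv), toluene, −78 °C; MeOH quench, basic aqueous wash (NaHCO3/NaOH)
Reagents that add atoms: none
Why: Corey–Bakshi–Shibata reduction gives clean 1,2-reduction of α-substituted cyclic enones; the isopropyl-bearing alkenyl arm acts as the large group so that the (R)-catalyst should deliver hydride to the face that gives the (S)-carbinol at C4, the sense being checked on the first batch by Mosher ester analysis (the (S)-catalyst is used if the arms are read the other way) and the work-up kept basic because acid would expel methanol and rearomatize the product.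

Step 7
Reactants: 9 (4S)-quinol ketal
Product: 10 (4S)-4-(tert-butyldimethylsilyloxy)-2-[(tert-butyldimethylsilyloxy)methyl]-5-isopropyl-1,1-dimethoxycyclohexa-2,5-diene (bis-silyl ether)
Conditions: TBSCl, imidazole, DMAP (cat.), DMF, rt, on the crude carbinol
Reagents that add atoms: tert-butyldimethylsilyl chloride, CC(C)(C)[Si](C)(C)Cl
Why: Imidazole-mediated silylation of the secondary allylic alcohol is standard and stays on the basic side, which is preferred here over a Lewis-acidic silyl triflate that could ionize the ketal; the C4 centre is untouched.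

Step 8
Reactants: 10 bis-silyl ether
Product: 12 (4S,5R,6R)-4-(tert-butyldimethylsilyloxy)-2-[(tert-butyldimethylsilyloxy)methyl]-5-isopropyl-1,1-dimethoxycyclohex-2-en-6-ol (C4–OSi and isopropyl on one face, C6–OH on the other), via C6 alkylborane 11 (not isolated)
Conditions: BH3·THF (1.1 equiv), THF, −20 to 0 °C; then 30% H2O2, 3 M NaOH, 0 °C
Reagents that add atoms: hydrogen peroxide, OO
Why: BH3 adds across C5=C6 through the concerted four-centre transition state, boron to the less substituted C6 and hydrogen to C5 on the same face, and alkaline H2O2 then turns C6–B into C6–O by 1,2-migration with retention; no ring is closed. The closest known reaction type is the anti-selective hydroboration–oxidation of 2-alkyl-substituted cyclic allylic silyl ethers, together with the routine oxidation of the β-alkoxy boranes obtained from cyclic enol ethers. C5 and C6 are created together and both are controlled by C4: allylic 1,2-strain with the C5 isopropyl group tilts the C4 silyloxy group pseudoaxial over its own face of the nearly flat 1,4-diene, the ketal carbon looks the same from both faces, and borane therefore arrives anti to the silyloxy group, leaving the isopropyl cis to the C4 oxygen and the C6 oxygen trans to both. Regioselectivity is doubly secured, because the substitution pattern and the inductive pull of the two ketal oxygen atoms each direct boron to C6. Site selectivity rests on C5=C6 being the more electron-rich olefin (alkyl donor), whereas C2=C3 is flanked by three oxygenated allylic carbons and has steric and inductive regiochemical preferences that oppose each other. Borane 11 carries a β-methoxy group, so it is made with about one equivalent of BH3 below 0 °C and oxidized at once so that loss of methoxide cannot compete.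

Step 9
Reactants: 12 C6 alcohol
Product: 13 (4S,5R,6R)-6-acetoxy-4-(tert-butyldimethylsilyloxy)-2-[(tert-butyldimethylsilyloxy)methyl]-5-isopropyl-1,1-dimethoxycyclohex-2-ene
Conditions: Ac2O, pyridine, DMAP (cat.), CH2Cl2, rt
Reagents that add atoms: acetic anhydride, CC(=O)OC(C)=O
Why: DMAP-catalysed acyl transfer acetylates even hindered secondary alcohols, and the C6 hydroxyl is the only free one, so no selectivity is needed and no stereocentre is touched.

Step 10
Reactants: 13 C6 acetate
Product: 15 (4S,5S,6R)-6-acetoxy-4-hydroxy-2-(hydroxymethyl)-5-isopropylcyclohex-2-en-1-one, via C4 silyloxy enone 14 (not isolated)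
Conditions: 48% aq. HF, MeCN, 0 °C to rt
Reagents that add atoms: water, O
Why: One mildly acidic operation hydrolyses the allylic dimethyl ketal to the C1 enone and cleaves both silyl ethers (the hindered C4 ether is expected to go last); the acetate is stable to aqueous acid and cannot migrate to C4 because the C4 and C6 oxygen atoms are trans-1,3, and without base C6 is not epimerized.

Step 11
Reactants: 15 (4S,5S,6R)-6-acetoxy-4-hydroxy-2-(hydroxymethyl)-5-isopropylcyclohex-2-en-1-one; 16 tiglic acid
Product: 19 (4S,5S,6R)-6-acetoxy-5-isopropyl-4-(tigloyloxy)-2-(tigloyloxymethyl)cyclohex-2-en-1-one (CNP0218511.1), via mixed anhydride 17 (not isolated), via C7 monotiglate 18 (not isolated)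
Conditions: 16 (3 equiv), 2,4,6-trichlorobenzoyl chloride, Et3N, toluene, rt; then 15, DMAP, 0 °C to rt
Reagents that add atoms: none
Why: Yamaguchi esterification: DMAP opens the mixed anhydride at the unhindered tigloyl carbonyl and transfers the acyl group first to the primary C7 hydroxyl and then to the secondary C4 hydroxyl, with no new stereocentre and no olefin isomerization to fear because the tiglate is the stable (E)-isomer.

**Compound list**

1 | methyl 4-bromo-3-hydroxybenzoate | COC(=O)c1ccc(Br)c(O)c1 | starting material
2 | isopropenylboronic acid pinacol ester (2-isopropenyl-4,4,5,5-tetramethyl-1,3,2-dioxaborolane) | CC(=C)B1OC(C)(C)C(C)(C)O1 | starting material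
3 | methyl 3-hydroxy-4-(prop-1-en-2-yl)benzoate | COC(=O)c1ccc(C(C)=C)c(O)c1 | intermediate
4 | methyl 3-hydroxy-4-isopropylbenzoate | COC(=O)c1ccc(C(C)C)c(O)c1 | intermediate
5 | 5-(hydroxymethyl)-2-isopropylphenol | CC(C)c1ccc(CO)cc1O | intermediate
6 | 5-[(tert-butyldimethylsilyloxy)methyl]-2-isopropylphenol | CC(C)c1ccc(CO[Si](C)(C)C(C)(C)C)cc1O | intermediate
7 | 5-[(tert-butyldimethylsilyloxy)methyl]-2-isopropyl-4-methoxyphenol (not isolated) | CC(C)c1cc(OC)c(CO[Si](C)(C)C(C)(C)C)cc1O | intermediate
8 | 5-[(tert-butyldimethylsilyloxy)methyl]-2-isopropyl-4,4-dimethoxycyclohexa-2,5-dien-1-one | CC(C)C1=CC(OC)(OC)C(CO[Si](C)(C)C(C)(C)C)=CC1=O | intermediate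
9 | (1S)-5-[(tert-butyldimethylsilyloxy)methyl]-2-isopropyl-4,4-dimethoxycyclohexa-2,5-dien-1-ol | CC(C)(C)[Si](C)(C)OCC1=C[C@H](O)C(C(C)C)=CC1(OC)OC | intermediate
10 | (4S)-4-(tert-butyldimethylsilyloxy)-2-[(tert-butyldimethylsilyloxy)methyl]-5-isopropyl-1,1-dimethoxycyclohexa-2,5-diene (target numbering) | CC(C)(C)[Si](C)(C)OCC1=C[C@H](O[Si](C)(C)C(C)(C)C)C(C(C)C)=CC1(OC)OC | intermediate
11 | C6 monoalkylborane of 10: BH2 on C6 and the new hydrogen on C5 on the same face, opposite to the C4 silyloxy group (not isolated) | CC(C)(C)[Si](C)(C)OCC1=C[C@H](O[Si](C)(C)C(C)(C)C)[C@H](C(C)C)[C@@H]([BH2])C1(OC)OC | intermediate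
12 | (4S,5R,6R)-4-(tert-butyldimethylsilyloxy)-2-[(tert-butyldimethylsilyloxy)methyl]-5-isopropyl-1,1-dimethoxycyclohex-2-en-6-ol (target numbering) | CC(C)(C)[Si](C)(C)OCC1=C[C@H](O[Si](C)(C)C(C)(C)C)[C@H](C(C)C)[C@@H](O)C1(OC)OC | intermediate
13 | (4S,5R,6R)-6-acetoxy-4-(tert-butyldimethylsilyloxy)-2-[(tert-butyldimethylsilyloxy)methyl]-5-isopropyl-1,1-dimethoxycyclohex-2-ene (target numbering) | CC(C)(C)[Si](C)(C)OCC1=C[C@H](O[Si](C)(C)C(C)(C)C)[C@H](C(C)C)[C@@H](OC(C)=O)C1(OC)OC | intermediate
14 | (4S,5R,6R)-6-acetoxy-4-(tert-butyldimethylsilyloxy)-2-(hydroxymethyl)-5-isopropylcyclohex-2-en-1-one (not isolated) | OCC1=C[C@H](O[Si](C)(C)C(C)(C)C)[C@H](C(C)C)[C@@H](OC(C)=O)C1=O | intermediate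
15 | (4S,5S,6R)-6-acetoxy-4-hydroxy-2-(hydroxymethyl)-5-isopropylcyclohex-2-en-1-one | OCC1=C[C@H](O)[C@H](C(C)C)[C@@H](OC(C)=O)C1=O | intermediate
16 | tiglic acid ((E)-2-methylbut-2-enoic acid) | C/C=C(\C)C(=O)O | starting material
17 | tiglic 2,4,6-trichlorobenzoic anhydride (not isolated) | C/C=C(\C)C(=O)OC(=O)c1c(Cl)cc(Cl)cc1Cl | intermediate
18 | (4S,5S,6R)-6-acetoxy-4-hydroxy-5-isopropyl-2-(tigloyloxymethyl)cyclohex-2-en-1-one (not isolated) | C/C=C(\C)C(=O)OCC1=C[C@H](O)[C@H](C(C)C)[C@@H](OC(C)=O)C1=O | intermediate
19 | (4S,5S,6R)-6-acetoxy-5-isopropyl-4-(tigloyloxy)-2-(tigloyloxymethyl)cyclohex-2-en-1-one (CNP0218511.1) | C/C=C(\C)C(=O)OCC1=C[C@H](OC(=O)/C(C)=C/C)[C@H](C(C)C)[C@@H](OC(C)=O)C1=O | target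

**Step count and risks**

Total step count: 11 steps.
Longest linear sequence: 11 steps (1 to 19); 2 and 16 are bought and enter in steps 1 and 11.

Steps most likely to fail:

1. Step 8. Borane may add to the C2=C3 olefin or to both olefins, and the C6 borane may lose its β-methoxide before it is oxidized. The fallback sets out from 8 and comes back at 12, and it reverses the polarity of the boron addition. Copper-catalysed enantioselective conjugate borylation of the dienone (CuCl, NaOtBu, a chiral bisphosphine ligand whose enantiomer is chosen for the required face, B2pin2, MeOH, THF) delivers boron as a nucleophile to C6, the only β-carbon that carries hydrogen, since C2 is fully substituted. This gives the (5S,6R)-β-boryl ketone F1, in which C5 equilibrates next to the ketone to the trans arrangement and the pinacol boronate does not expel methoxide. Oxidation with NaBO3·4H2O gives the (5R,6R)-β-hydroxy ketone F2. Hydroxyl-directed Evans–Saksena reduction (Me4NBH(OAc)3, MeCN/AcOH, −30 °C) delivers hydride intramolecularly and gives the (4S,5S,6R)-trans-1,3-diol F3. Silylation of the less hindered allylic C4 hydroxyl (TBSCl, imidazole, DMF, 0 °C), in preference to the C6 hydroxyl next to the quaternary ketal carbon, returns 12.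

2. Step 6. The oxazaborolidine may discriminate poorly between the two alkenyl arms of the dienone, so that the facial selectivity of hydride delivery is insufficient. The fallback sets out from 8 and comes back at 9. Luche reduction (NaBH4, CeCl3·7H2O, MeOH, −78 °C) gives the racemic quinol ketal F4. Lipase-mediated kinetic resolution (Burkholderia cepacia lipase or Candida antarctica lipase B, vinyl acetate, tert-butyl methyl ether, rt) should acetylate the (R)-alcohol to the (R)-acetate F5, which is removed by chromatography, and leave (S)-alcohol 9. Running the acylation past half conversion raises the enantiopurity of the remaining alcohol even if the enzyme is only moderately selective, and the neutral medium suits the acid-sensitive ketal.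

3. Step 5. The first oxidation stage of the para-unsubstituted phenol may be unselective (attack at the free ortho carbon, over-oxidation or oxidative coupling), so that the monoketal forms inefficiently. The fallback sets out from 6 and comes back at 8, and it installs the para oxygen before the dearomatization. Para-bromination (NBS, MeCN, 0 °C) gives 4-bromo-5-[(tert-butyldimethylsilyloxy)methyl]-2-isopropylphenol F6. Copper-mediated methoxylation (NaOMe, CuBr, MeOH/DMF, 100 °C), a transformation well known on free bromophenols, gives p-methoxyphenol 7, which is now isolated. A single oxidation with PhI(OAc)2 (1.1 equiv) in MeOH at 0 °C, the standard route from p-methoxyphenols to quinone monoketals, then gives 8.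

**Further compounds**

F1 | step 8 | (5S,6R)-2-[(tert-butyldimethylsilyloxy)methyl]-5-isopropyl-1,1-dimethoxy-6-(4,4,5,5-tetramethyl-1,3,2-dioxaborolan-2-yl)cyclohex-2-en-4-one (target numbering) | CC(C)(C)[Si](C)(C)OCC1=CC(=O)[C@H](C(C)C)[C@@H](B2OC(C)(C)C(C)(C)O2)C1(OC)OC
F2 | step 8 | (5R,6R)-2-[(tert-butyldimethylsilyloxy)methyl]-6-hydroxy-5-isopropyl-1,1-dimethoxycyclohex-2-en-4-one (target numbering) | CC(C)(C)[Si](C)(C)OCC1=CC(=O)[C@H](C(C)C)[C@@H](O)C1(OC)OC
F3 | step 8 | (4S,5S,6R)-2-[(tert-butyldimethylsilyloxy)methyl]-5-isopropyl-1,1-dimethoxycyclohex-2-ene-4,6-diol (target numbering) | CC(C)(C)[Si](C)(C)OCC1=C[C@H](O)[C@H](C(C)C)[C@@H](O)C1(OC)OC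
F4 | step 6 | racemic 5-[(tert-butyldimethylsilyloxy)methyl]-2-isopropyl-4,4-dimethoxycyclohexa-2,5-dien-1-ol | CC(C)(C)[Si](C)(C)OCC1=CC(O)C(C(C)C)=CC1(OC)OC
F5 | step 6 | (1R)-5-[(tert-butyldimethylsilyloxy)methyl]-2-isopropyl-4,4-dimethoxycyclohexa-2,5-dien-1-yl acetate | CC(C)(C)[Si](C)(C)OCC1=C[C@@H](OC(C)=O)C(C(C)C)=CC1(OC)OC
F6 | step 5 | 4-bromo-5-[(tert-butyldimethylsilyloxy)methyl]-2-isopropylphenol | CC(C)c1cc(Br)c(CO[Si](C)(C)C(C)(C)C)cc1O
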